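**Plan**

1. Retrosynthesis: the quinone carbonyl that lies between the two ring CH carbons is traced back to the nitro group of a 4-nitrophenol. Both ring C=C bonds, each between a CH carbon and its substituted neighbour, are then cut in one [3+3] disconnection.
2. Enabling feature: the other ring carbonyl, with the OMe-bearing carbon on one side and the chain-bearing carbon on the other, is the carbonyl of an acyclic ketone with two α-carbons. The remaining CH–C–CH unit of the six-membered ring is a symmetrical 1,3-dialdehyde (nitromalonaldehyde), so only one orientation of union exists.
3. The ketone half, 18-methoxy-17-oxooctadecanoic acid, is cut between its α-carbon and the chain into methyl 4-methoxyacetoacetate and a C15 ω-bromo ester.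
4. Forward: the chain is joined first (esterification, acetoacetic ester alkylation, hydrolysis with decarboxylation). The only ring is then formed in one annulation, and NO2 → NH2 → C=O gives the quinone.
5. Stereochemistry: the target has no stereocentre. The one stereocentre on the way (C-2 of 4, racemic) is erased by the decarboxylation.

Key step: step 4

Assumption: sodium nitromalonaldehyde monohydrate (7) is used as the purchased salt; it is sensitive to shock and heat and should be handled in small portions.

**Step 1**
Reactants: 1 15-bromopentadecanoic acid
Product: 2 methyl 15-bromopentadecanoate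
Conditions: MeOH, H2SO4 (cat.), reflux
Reagents that add atoms: methanol, CO
Why: Fischer esterification with methanol as solvent drives the equilibrium to the ester, so that the carboxylate can neither act as a nucleophile nor consume base in step 2.

**Step 2**
Reactants: 2 methyl 15-bromopentadecanoate; 3 methyl 4-methoxy-3-oxobutanoate (methyl 4-methoxyacetoacetate)
Product: 4 dimethyl 2-(2-methoxyacetyl)heptadecanedioate (racemic)
Conditions: 3 (1.5 equiv), NaH (1.4 equiv), THF, 0 °C; then 2, NaI (cat.), DMF, 60 °C
Reagents that add atoms: none
Why: Acetoacetic ester alkylation, in which the doubly stabilised sodium enolate of 3 is C-alkylated by the unhindered primary bromide (SN2 with iodide catalysis) while the excess of 3 limits dialkylation; the new stereocentre at C-2 forms as a racemate and is removed in step 3.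

**Step 3**
Reactants: 4 dimethyl 2-(2-methoxyacetyl)heptadecanedioate
Product: 6 18-methoxy-17-oxooctadecanoic acid, via β-keto diacid 5 (not isolated)
Conditions: AcOH/6 M HCl (2:1), 100 °C
Reagents that add atoms: water, O
Why: Acid-catalysed hydrolysis of both methyl esters is followed by thermal decarboxylation of the β-keto acid 5 through its cyclic six-membered transition state (ketonic cleavage of an acetoacetic ester); acid is chosen over hydroxide to avoid retro-Claisen cleavage, and the methyl ether and the ketone are inert.

**Step 4**
Reactants: 6 18-methoxy-17-oxooctadecanoic acid; 7 sodium nitromalonaldehyde monohydrate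
Product: 9 15-(2-hydroxy-3-methoxy-5-nitrophenyl)pentadecanoic acid, via open-chain nitro enal 8 (not isolated)
Conditions: NaOH (2.2 equiv), EtOH/H2O (1:1), 7 (1.2 equiv), rt to 45 °C, 2–3 d; then 2 M HCl, 0 °C
Reagents that add atoms: none
Why: Hydroxide generates the enolate of 6 (expected first at the more acidic methoxy-bearing α-carbon; the other order converges on the same product), which adds to one formyl group of the nitromalonaldehyde anion and loses water by E1cB to give 8; the second α-carbon then adds intramolecularly to the remaining formyl group, a second dehydration follows, and a proton shift from the nitro-bearing carbon to oxygen delivers the 4-nitrophenoxide, whose aromatic stabilisation makes the otherwise reversible aldol sequence irreversible. The closest known reaction type is the Hill condensation of sodium nitromalonaldehyde with ketones that carry two α-methylene groups, a [3+3] benzannulation that gives 2,6-disubstituted 4-nitrophenols. The six-membered ring closes by intramolecular aldol addition in the 6-(enolexo)-exo-trig mode. No stereocentre is created. The step needs 1:1 cross-condensation in preference to self-aldol of 6, and a single orientation of the two halves: the first should be secured by the higher electrophilicity of the formyl groups and by the intramolecular second aldol, the second by the mirror symmetry of the three-carbon dialdehyde and by the fact that 6 has only two enolisable carbons, which end up on either side of the phenolic carbon. The nitro group both stabilises the dialdehyde as a non-enolisable salt and marks the carbon that becomes the second quinone carbonyl.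

**Step 5**
Reactants: 9 15-(2-hydroxy-3-methoxy-5-nitrophenyl)pentadecanoic acid
Product: 12 15-(5-methoxy-3,6-dioxocyclohexa-1,4-dien-1-yl)pentadecanoic acid, via aminophenol 10 (not isolated), via quinone monoimine 11 (not isolated)
Conditions: H2 (1 atm), Pd/C, MeOH, rt; filter under Ar; then FeCl3 (3 equiv), 0.5 M HCl/EtOAc, 0 °C
Reagents that add atoms: water, O
Why: Catalytic hydrogenation reduces the nitro group to the amine, and the electron-rich p-aminophenol 10 should then be oxidised by two equivalents of trivalent iron to the quinone monoimine 11, whose iminium form is hydrolysed by the aqueous acid to the p-quinone (classical aminophenol-to-quinone oxidation); the acid keeps unoxidised amine protonated and the ethyl acetate layer takes the quinone away from it.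

**Compound list**

1 | 15-bromopentadecanoic acid | OC(=O)CCCCCCCCCCCCCCBr | starting material
2 | methyl 15-bromopentadecanoate | COC(=O)CCCCCCCCCCCCCCBr | intermediate
3 | methyl 4-methoxy-3-oxobutanoate | COCC(=O)CC(=O)OC | starting material
4 | dimethyl 2-(2-methoxyacetyl)heptadecanedioate (racemic) | COCC(=O)C(C(=O)OC)CCCCCCCCCCCCCCC(=O)OC | intermediate
5 | 2-(2-methoxyacetyl)heptadecanedioic acid (racemic, not isolated) | COCC(=O)C(C(=O)O)CCCCCCCCCCCCCCC(=O)O | intermediate
6 | 18-methoxy-17-oxooctadecanoic acid | COCC(=O)CCCCCCCCCCCCCCCC(=O)O | intermediate
7 | sodium nitromalonaldehyde monohydrate | O=CC(C=O)=[N+]([O-])[O-].[Na+].O | starting material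
8 | (18E)-18-methoxy-20-nitro-17,21-dioxohenicos-18-enoic acid (racemic at C-20, present in the flask as its delocalised sodium salt, not isolated) | CO/C(=C/C(C=O)[N+](=O)[O-])C(=O)CCCCCCCCCCCCCCCC(=O)O | intermediate
9 | 15-(2-hydroxy-3-methoxy-5-nitrophenyl)pentadecanoic acid | COc1cc(cc(CCCCCCCCCCCCCCC(=O)O)c1O)[N+](=O)[O-] | intermediate
10 | 15-(5-amino-2-hydroxy-3-methoxyphenyl)pentadecanoic acid (not isolated) | COc1cc(N)cc(CCCCCCCCCCCCCCC(=O)O)c1O | intermediate
11 | 15-(3-imino-5-methoxy-6-oxocyclohexa-1,4-dien-1-yl)pentadecanoic acid (imine geometry not fixed, not isolated) | COC1=CC(=N)C=C(CCCCCCCCCCCCCCC(=O)O)C1=O | intermediate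
12 | 15-(5-methoxy-3,6-dioxocyclohexa-1,4-dien-1-yl)pentadecanoic acid | COC1=CC(=O)C=C(CCCCCCCCCCCCCCC(=O)O)C1=O | target

**Step count and risks**

Total step count: 5. Longest linear sequence: 5 steps (1 → 2 → 4 → 6 → 9 → 12).

Steps most likely to fail:

Step 4. Self-aldol condensation of the ketone and base-induced decomposition of the nitromalonaldehyde salt may outrun the double aldol, or the open-chain intermediate may fail to close. Fallback, from 2 to 12, in which the ring is bought instead of built: zinc insertion into 2 (Zn dust, LiCl, THF, 50 °C) should give (15-methoxy-15-oxopentadecyl)zinc bromide F1. Commercial 2-bromo-6-methoxyphenol is acetylated (Ac2O, pyridine) to 2-bromo-6-methoxyphenyl acetate F2. Negishi coupling of F1 and F2 (Pd(OAc)2, SPhos, THF, rt) should give methyl 15-(2-acetoxy-3-methoxyphenyl)pentadecanoate F3. LiOH in THF/H2O removes both esters to give 15-(2-hydroxy-3-methoxyphenyl)pentadecanoic acid F4. Teuber oxidation of this 2,6-disubstituted phenol with Fremy's salt, (KSO3)2NO, in buffered aqueous acetone should give 12 directly.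

Step 5. Conjugate addition of still unoxidised aminophenol to the quinone as it forms, or slow hydrolysis of the imine, may divert material to aminoquinones and dimers. Fallback, from 9 to 12, in which the nitrogen is removed before the oxygen is introduced: 9 is hydrogenated to 10 as above, and 10 is diazotised (NaNO2, aqueous HCl, 0 °C) to 3-(14-carboxytetradecyl)-4-hydroxy-5-methoxybenzenediazonium chloride F5. Reduction with H3PO2 should give the phenol acid F4 of the preceding fallback, and the Teuber oxidation described there carries it to 12.

Step 2. O-alkylation and dialkylation of the β-keto ester, or slow displacement at the long-chain bromide, may lower the supply of 4. Fallback, from 2 to 4, by condensation and reduction instead of substitution: Kornblum oxidation of 2 (DMSO, NaHCO3, NaI cat., 120 °C) should give methyl 15-oxopentadecanoate F6. Knoevenagel condensation of F6 with 3 (piperidine, AcOH, toluene, water removal) should give dimethyl 2-(2-methoxyacetyl)heptadec-2-enedioate F7. Hydrogenation of the alkene (H2, Pd/C, EtOAc) returns to 4.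

**Further compounds**

F1 | step 4 | (15-methoxy-15-oxopentadecyl)zinc bromide | COC(=O)CCCCCCCCCCCCCC[Zn]Br
F2 | step 4 | 2-bromo-6-methoxyphenyl acetate | COc1cccc(Br)c1OC(C)=O
F3 | step 4 | methyl 15-(2-acetoxy-3-methoxyphenyl)pentadecanoate | COc1cccc(CCCCCCCCCCCCCCC(=O)OC)c1OC(C)=O
F4 | step 4 | 15-(2-hydroxy-3-methoxyphenyl)pentadecanoic acid | COc1cccc(CCCCCCCCCCCCCCC(=O)O)c1O
F5 | step 5 | 3-(14-carboxytetradecyl)-4-hydroxy-5-methoxybenzenediazonium chloride | COc1cc([N+]#N)cc(CCCCCCCCCCCCCCC(=O)O)c1O.[Cl-]
F6 | step 2 | methyl 15-oxopentadecanoate | COC(=O)CCCCCCCCCCCCCC=O
F7 | step 2 | dimethyl 2-(2-methoxyacetyl)heptadec-2-enedioate (E/Z mixture) | COCC(=O)C(C(=O)OC)=CCCCCCCCCCCCCCC(=O)OC
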